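The target is a leftover: in the beta run substrate already reads 0% at 2.50 min, and target then slides from 98.8% to 82.5% at 30.0 min as it turns into over-reaction product.

in all of them: substrate 0.10 M
- beta: free enzyme 70 µM; added ligand 26 µM; temperature 32 °C; run made earlier
- zeta: free enzyme 110 µM; added ligand 26 µM; temperature 49 °C; run made earlier
- alpha: free enzyme 50 µM; added ligand 52 µM; temperature 32 °C; run made earlier
- south-west: free enzyme 50 µM; added ligand 26 µM; temperature 55 °C; time 12 min
- south: free enzyme 50 µM; added ligand 26 µM; at 25 °C until 8.0 min, from then on at 55 °C; time 12 min
- south-east: free enzyme 50 µM; added ligand 26 µM; temperature 25 °C; time 12 min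

- beta (time / min: target / %, substrate / %): 2.50: 98.8, 0; 4.00: 97.6, 0; 8.00: 95.8, 0; 15.0: 90.7, 0; 30.0: 82.5, 0
- zeta (time / min: target / %, substrate / %): 2.00: 92.3, 1.1; 4.00: 84.3, 0.6; 6.00: 76.2, 0; 8.00: 69.5, 0; 10.0: 63.6, 0
- alpha (time / min: target / %, substrate / %): 2.50: 98.5, 0; 4.00: 97.7, 0; 8.00: 95.7, 0; 15.0: 90.9, 0.2; 30.0: 82.9, 0.9

(readings scatter by 0.5 percentage points)

- what may be going on: free enzyme -> unfolded enzyme; substrate + free enzyme -> target + free enzyme; free enzyme + added ligand <-> idle complex; target -> over-reaction product

- the best flask by amount of target, in percent of the substrate charged; "all alike" if 1.5 percentage points covers them all (south-west / south / south-east / all alike)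
- amount of target at the end, in percent of the substrate charged, south-west
- amount of target at the end, in percent of the substrate charged, south
- amount of target at the end, in percent of the substrate charged, south-east

So work in powers of ten. Read as a first-order decay, the common logarithm of target falls with a slope s of 0.00285 /min at 32 °C in the beta run, and of 0.0202 /min at 49 °C in the zeta run. Running the logarithm of s straight against reciprocal temperature (Arrhenius) carries these readings on to 0.0385 /min at 55 °C. Target there needs 26.0 min to fall by one power of ten: call this the decade time, D, the decimal reduction time of the sterilisers.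

By my own reckoning, south-west spends 0.462 of a decade hot, so a charge converted at once would end near 34.5%. South spends 0.154 of a decade hot, which is a factor of 0.702.

The forecast names south-east, with 23% for south-west, 68% for south and 96.8% for south-east. Its figure for south-west lies lower than my estimate for a charge converted at once, since it says that flask “may therefore stall before full conversion”.

South-west gives 5.52%, south 69.3% and south-east 96.9%, so south-east is best, and the forecast stood 17 percentage points high for south-west.

    free enzyme → unfolded enzyme (k = 2.10 × 10⁻⁵ /s, Ea = 263 kJ/mol)
    substrate + free enzyme → target + free enzyme, rate k2*[substrate]*[free enzyme]/(1 + ([substrate]/Km2) + ([substrate]/Ksi2)^2) (8.70 mM, 0.0660 M, k = 9300 /M/s, Ea = 14.0 kJ/mol)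
    free enzyme + added ligand ⇌ idle complex, settled at all times (K = 23000 /M, ΔH = −11.0 kJ/mol)
    target → over-reaction product (k = 4.50 × 10⁻⁵ /s, Ea = 94.0 kJ/mol)
    (constants at 25 °C)

South-west holds substrate at 84.5% at 6.00 min and 84.5% at 12.0 min, with free enzyme at 0% of the catalyst charged. From its 9.27% of target at 6.00 min, D predicts 5.45% at 12.0 min, against the 5.52% found. The same line puts D at 136 min for 40 °C, so a flask like south-east kept at that temperature should end at 81.6%, and it gives 82.3%.

All runs are simulated for substances that don't exist; the scatter is artificial.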